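## Retrosynthetic overview
1. Target 20 is the C9 acetate of portentol 19, so the last step is an O-acetylation.
2. The bridged lactone, the cyclohexanone and the spiro centre are cut in one operation. This is a formal inverse-demand [4+2] (bonds C5–C6 and C2–C7) between the achiral 4-silyloxy-3,5-dimethyl-2-pyrone 15 and the Z-exocyclic enol ether 10.
3. 10 comes from ethylidenation of δ-lactone 9. Lactone 9 comes from hydroboration and lactonisation of anti-aldol 5, which comes from a catalytic asymmetric aldol of a propanoate ketene acetal with tiglaldehyde.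
4. 15 comes from pentan-3-one by carboxylation, γ-formylation/cyclisation and O-silylation.
5. Ring order: the oxane ring first (as δ-lactone, step 4), then the pyrone ring (step 7), then the cyclohexanone ring, bridged lactone and spiro centre together (step 9).

Numbering used below (polyketide):
- C1 lactone C=O, C2 quaternary bridgehead, C3 ketone, C4 CHMe, C5 O-bearing bridgehead, C6 CHMe.
- C7 spiro carbon, C8 CHMe, C9 CH–O, C10 CHMe, C11 ring O–CHMe, C12 its methyl. O5 is the lactone ring oxygen and O11 the oxane oxygen.
- The α face of the oxane carries C8-Me, C9-O and C10-Me. The β face carries C11-Me.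

Assumption: the (S,S)-bisphosphoramide is taken to give Si-face attack on the enal; if this sense proves opposite, the mirror-image catalyst is used and nothing else changes. The IDPi enantiomer is the one that gives the matched anion.

## Route

Step 1
Reactants: 1 tert-butyl propanoate
Product: 2 (E)-1-tert-butoxy-1-(tert-butyldimethylsilyloxy)prop-1-ene
Conditions: LDA, THF, −78 °C; TBSCl, DMPU, −78 °C → rt
Reagents that add atoms: tert-butyldimethylsilyl chloride CC(C)(C)[Si](C)(C)Cl
Why: Kinetic ester enolisation followed by O-silylation (Ireland-type silyl ketene acetal formation) makes no stereocentre, and the E/Z ratio is uncritical because step 2 is stereoconvergent.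

Step 2
Reactants: 2 (E)-1-tert-butoxy-1-(tert-butyldimethylsilyloxy)prop-1-ene; 3 (E)-2-methylbut-2-enal (tiglaldehyde)
Product: 5 tert-butyl (2R,3S,4E)-3-hydroxy-2,4-dimethylhex-4-enoate, via trichlorosilyl aldolate 4 (not isolated)
Conditions: SiCl4 (1.1 equiv), (S,S)-BINAM-derived dimeric bisphosphoramide (5 mol %), CH2Cl2, −78 °C; sat. aq NaHCO3
Reagents that add atoms: none
Why: In this Lewis-base-catalysed Mukaiyama aldol the chiral phosphoramide-bound trichlorosilyl cation binds the conjugated aldehyde and the ketene acetal attacks its Si face through an open, anti-selective transition state, which sets C8 and C9 (8,9-anti) as the first stereocentres by metal-free asymmetric catalysis.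

Step 3
Reactants: 5 tert-butyl (2R,3S,4E)-3-hydroxy-2,4-dimethylhex-4-enoate
Product: 7 tert-butyl (2R,3R,4R,5R)-3,5-dihydroxy-2,4-dimethylhexanoate, via organoborane 6 (not isolated)
Conditions: BH3·THF (2.5 equiv), THF, −20 → 0 °C; then 3 M NaOH, 30% H2O2, 0 °C
Reagents that add atoms: hydrogen peroxide OO
Why: In this substrate-controlled hydroboration–oxidation boron goes to the less substituted C11 and attacks the H-eclipsed allylic conformer anti to the C8 chain (Still–Barrish/Houk model, 9,10-anti), syn addition to the E-alkene gives 10,11-anti, and oxidation proceeds with retention.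

Step 4
Reactants: 7 tert-butyl (2R,3R,4R,5R)-3,5-dihydroxy-2,4-dimethylhexanoate
Product: 9 (3R,4R,5R,6R)-3,5,6-trimethyl-4-(triethylsilyloxy)oxan-2-one, via hydroxy lactone 8 (not isolated)
Conditions: TFA–CH2Cl2 1:4, 0 °C → rt; evaporate with PhMe; TESOTf, 2,6-lutidine, CH2Cl2, 0 °C
Reagents that add atoms: triethylsilyl trifluoromethanesulfonate CC[Si](CC)(CC)OS(=O)(=O)C(F)(F)F
Why: Acidolysis of the tert-butyl ester and δ-lactonisation through the C11 hydroxyl give the chair lactone (three equatorial methyls, axial C9-OH) without touching a stereocentre, and silyl triflate protection masks the only free OH for the olefination.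

Step 5
Reactants: 9 (3R,4R,5R,6R)-3,5,6-trimethyl-4-(triethylsilyloxy)oxan-2-one
Product: 10 (2R,3R,4R,5R,6Z)-6-ethylidene-2,3,5-trimethyl-4-(triethylsilyloxy)oxane
Conditions: CH3CHBr2, TiCl4, Zn, TMEDA, PbCl2 (cat.), THF, 25 °C; Et3N/aq K2CO3 work-up, basic alumina
Reagents that add atoms: 1,1-dibromoethane CC(Br)Br
Why: Takai–Utimoto alkylidenation turns the lactone C=O regiospecifically into the exocyclic enol ether, and the Z isomer (methyl syn to O11) is favoured both by the intrinsic Z preference of the reaction and by A(1,3) strain with C8-Me in the E isomer.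

Step 6
Reactants: 11 pentan-3-one
Product: 12 methyl 2-methyl-3-oxopentanoate (racemic with a labile stereocentre)
Conditions: NaH (2.2 equiv), (MeO)2CO, THF, reflux; aq HCl
Reagents that add atoms: dimethyl carbonate COC(=O)OC
Why: Claisen-type C-carboxylation of the ketone enolate is driven by deprotonation of the β-keto ester, and the labile stereocentre it creates is erased in step 7.

Step 7
Reactants: 12 methyl 2-methyl-3-oxopentanoate
Product: 14 4-hydroxy-3,5-dimethyl-2H-pyran-2-one, via formyl keto ester 13 (not isolated)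
Conditions: LDA (2.2 equiv), THF, −78 → 0 °C; HCO2Me, −78 °C; aq HCl; crude, DBU, PhMe, 60 °C; aq HCl
Reagents that add atoms: methyl formate COC=O
Why: The Weiler dianion is acylated at its more reactive γ-carbon by the formate, and base-induced enol lactonisation of the 3,5-dioxo ester gives the achiral aromatic 4-hydroxy-2-pyrone.

Step 8
Reactants: 14 4-hydroxy-3,5-dimethyl-2H-pyran-2-one
Product: 15 4-(tert-butyldimethylsilyloxy)-3,5-dimethyl-2H-pyran-2-one
Conditions: TBSCl, imidazole, CH2Cl2, 0 °C → rt; filtration under argon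
Reagents that add atoms: tert-butyldimethylsilyl chloride CC(C)(C)[Si](C)(C)Cl
Why: O-silylation of the vinylogous acid removes the acidic proton, and either O-silyl regioisomer would converge on the same pyrylium ion in step 9.

Step 9
Reactants: 10 (2R,3R,4R,5R,6Z)-6-ethylidene-2,3,5-trimethyl-4-(triethylsilyloxy)oxane; 15 4-(tert-butyldimethylsilyloxy)-3,5-dimethyl-2H-pyran-2-one
Product: 19 portentol, via bis(silyloxy)pyrylium ion 16 (not isolated), via oxocarbenium ketene acetal 17 (not isolated), via bicyclic enol silane 18 (not isolated)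
Conditions: the matched enantiomer of IDPi (confined BINOL-derived imidodiphosphorimidate, NTf core, 5 mol %), 2 (10 mol %, silylium initiator and proton scavenger), PhMe, −60 → −20 °C; then HF·pyridine, pyridine, THF, 0 °C
Reagents that add atoms: none
Why: Proposed new method: the in situ silylated chiral IDPi transfers TBS+ to the lactone carbonyl of 15 to give ion pair 16, whose only unsubstituted electrophilic carbon C5 is attacked by the nucleophilic C6 of Z-enol ether 10 from the oxane β face (the α face is blocked by the axial C9-OTES) with C6-Me and O11 lying over the unsubstituted O5–C1 half of the ring rather than over C4-Me, and the resulting oxocarbenium ion 17 is captured at C7 by the silyl ketene acetal carbon C2 held above it with release of TBS+ for turnover, so that a suprafacial formal inverse-demand [4+2] sets C2, C5, C6 and C7 (Z geometry places C6-Me syn to O11) while the chiral anion reinforces the choice of pyrylium face, after which HF removes both silyl groups from 18 and the C3 enol is protonated at C4 from the open lactone-bridge side; the closest known reaction types are silylium/IDPi-catalysed Diels–Alder and Mukaiyama–Michael reactions of unsaturated esters, Lewis-acid-promoted inverse-demand Diels–Alder reactions of electron-poor 2-pyrones with vinyl ethers and tandem additions of enol silanes to 4-siloxybenzopyrylium salts, none shown on an electron-rich 4-oxy-2-pyrone or on a fully substituted enol-ether carbon.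

Step 10
Reactants: 19 portentol
Product: 20 portentol acetate (target)
Conditions: Ac2O, DMAP (cat.), pyridine, CH2Cl2, rt
Reagents that add atoms: acetic anhydride CC(=O)OC(C)=O
Why: DMAP-catalysed O-acylation of the only hydroxyl group (axial C9-OH) proceeds with retention at C9 and is mild enough to leave the ketone, the lactone and the enolisable C4 centre untouched.

## Compound list
1 | tert-butyl propanoate | CCC(=O)OC(C)(C)C | starting material
2 | (E)-1-tert-butoxy-1-(tert-butyldimethylsilyloxy)prop-1-ene | C/C=C(/O[Si](C)(C)C(C)(C)C)OC(C)(C)C | intermediate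
3 | (E)-2-methylbut-2-enal (tiglaldehyde) | C/C=C(\C)C=O | starting material
4 | trichlorosilyl aldolate (O-SiCl3 ether of 5) | CC(C)(C)OC(=O)[C@H](C)[C@H](O[Si](Cl)(Cl)Cl)/C(C)=C/C | intermediate
5 | tert-butyl (2R,3S,4E)-3-hydroxy-2,4-dimethylhex-4-enoate | CC(C)(C)OC(=O)[C@H](C)[C@H](O)/C(C)=C/C | intermediate
6 | organoborane (C11-BH2, C9-OBH2 adduct of 5) | CC(C)(C)OC(=O)[C@H](C)[C@H](OB)[C@H](C)[C@@H](C)B | intermediate
7 | tert-butyl (2R,3R,4R,5R)-3,5-dihydroxy-2,4-dimethylhexanoate | CC(C)(C)OC(=O)[C@H](C)[C@H](O)[C@H](C)[C@@H](C)O | intermediate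
8 | hydroxy lactone, (3R,4R,5S,6R)-4-hydroxy-3,5,6-trimethyloxan-2-one | O[C@@H]1[C@H](C)[C@@H](C)OC(=O)[C@@H]1C | intermediate
9 | (3R,4R,5R,6R)-3,5,6-trimethyl-4-(triethylsilyloxy)oxan-2-one | CC[Si](CC)(CC)O[C@@H]1[C@H](C)[C@@H](C)OC(=O)[C@@H]1C | intermediate
10 | (2R,3R,4R,5R,6Z)-6-ethylidene-2,3,5-trimethyl-4-(triethylsilyloxy)oxane | CC[Si](CC)(CC)O[C@@H]1[C@H](C)[C@@H](C)O/C(=C\C)[C@@H]1C | intermediate
11 | pentan-3-one | CCC(=O)CC | starting material
12 | methyl 2-methyl-3-oxopentanoate (racemic, labile centre) | CCC(=O)C(C)C(=O)OC | intermediate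
13 | formyl keto ester, methyl 2,4-dimethyl-3,5-dioxopentanoate | COC(=O)C(C)C(=O)C(C)C=O | intermediate
14 | 4-hydroxy-3,5-dimethyl-2H-pyran-2-one | CC1=COC(=O)C(C)=C1O | intermediate
15 | 4-(tert-butyldimethylsilyloxy)-3,5-dimethyl-2H-pyran-2-one | CC1=COC(=O)C(C)=C1O[Si](C)(C)C(C)(C)C | intermediate
16 | bis(silyloxy)pyrylium ion, 2,4-bis(TBSO)-3,5-dimethylpyrylium (IDPi counter-anion) | CC1=C[O+]=C(O[Si](C)(C)C(C)(C)C)C(C)=C1O[Si](C)(C)C(C)(C)C | intermediate
17 | oxocarbenium ketene acetal (C5–C6 bond formed, C7=O11+ cation, 2H-pyran bis-silyl dienol ether; IDPi counter-anion) | CC[Si](CC)(CC)O[C@@H]1[C@H](C)[C@@H](C)[O+]=C([C@@H]1C)[C@@H](C)[C@H]1OC(O[Si](C)(C)C(C)(C)C)=C(C)C(O[Si](C)(C)C(C)(C)C)=C1C | intermediate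
18 | bicyclic enol silane (C3-OTBS enol ether, C9-OTES form of 19) | CC[Si](CC)(CC)O[C@@H]1[C@H](C)[C@@H](C)O[C@@]2([C@@H]1C)[C@@H](C)[C@H]1OC(=O)[C@]2(C)C(O[Si](C)(C)C(C)(C)C)=C1C | intermediate
19 | portentol, 4'-hydroxy-3',4,5',6,6',7-hexamethylspiro[2-oxabicyclo[2.2.2]octane-8,2'-oxane]-3,5-dione, same spatial configuration as 20 | O[C@@H]1[C@H](C)[C@@H](C)O[C@@]2([C@@H]1C)[C@@H](C)[C@H]1OC(=O)[C@]2(C)C(=O)[C@H]1C | intermediate
20 | portentol acetate, 4'-acetoxy-3',4,5',6,6',7-hexamethylspiro[2-oxabicyclo[2.2.2]octane-8,2'-oxane]-3,5-dione; polyketide numbering 2S,4S,5R,6S,7S,8R,9R,10R,11R | CC(=O)O[C@@H]1[C@H](C)[C@@H](C)O[C@@]2([C@@H]1C)[C@@H](C)[C@H]1OC(=O)[C@]2(C)C(=O)[C@H]1C | target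

## Step count and risks
Total steps: 10. Longest linear sequence: 7 (steps 1, 2, 3, 4, 5, 9, 10).

**Most likely to fail, first: step 9 (the proposed new reaction).**
- Ion 16 may be too weak an electrophile.
- Traces of acid may isomerise 10 to the endocyclic enol ether, which then loses the allylic silyloxy group.
- Face or orientation control may be poor.
- Any Michael adduct that fails to close in the cold should still be driven to 19 in the acidic HF work-up through the hemiketal/oxocarbenium closure.

The fallback uses only known chemistry, sets out from lactone 9 and keto ester 12, and comes back at 19. But-2-enylmagnesium chloride is added to 9 (THF, −78 °C, γ-attack) to give the α-methylallyl hemiketal F1. This is fixed as the axial methyl ketal F2 (MeOH, HC(OMe)3, cat. CSA, −20 °C). Ozonolysis of the vinyl group (O3, then Me2S) gives the ketal aldehyde F3. Addition of the Weiler dianion of 12 (NaH, n-BuLi, THF, −78 °C) gives the δ-hydroxy-β-keto ester F4. Wet TFA in CH2Cl2 then lactonises F4, ionises the ketal to the C7 oxocarbenium ion, closes C2–C7 in the biomimetic β-keto-lactone spirocyclisation, and removes the TES group to give 19. C4 and C6 can equilibrate under these conditions. The C5 epimers must be separated at the stage of F4, so this path is longer and less selective.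

**Second: step 5.** Lactones are poorer substrates than open-chain esters in Takai–Utimoto alkylidenation, and 10 is acid-labile. The fallback sets out from 9 and comes back at 10 by a modified Julia olefination of the lactone. 2-(Ethylsulfonyl)benzothiazole and LiHMDS (THF, −78 °C) add to 9 to give the hemiketal sulfone F5. DBU (THF, rt) then triggers the Smiles rearrangement and elimination, which places the double bond only at C6=C7. The Z isomer is again favoured by A(1,3) strain.

**Third: step 3.** The diastereoselectivity for an E-trisubstituted allylic alcohol may be only moderate, and the alkoxyborane may start to reduce the neighbouring ester. The fallback sets out from 5 and comes back at 8. LiAlH4 (Et2O, 0 °C) removes the ester problem by giving the ene-diol F6. Hydroboration with thexylborane followed by NaOH/H2O2 gives the triol F7, whose diastereomers are separable. TEMPO/PhI(OAc)2 (CH2Cl2) oxidises only the primary alcohol, and the lactol formed with the C11 hydroxyl is oxidised on to hydroxy lactone 8. Compound 8 is then silylated as in the second stage of step 4.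

## Further compounds
F1 | step 9 | (3R,4R,5R,6R)-2-(but-3-en-2-yl)-3,5,6-trimethyl-4-(triethylsilyloxy)oxan-2-ol (axial OH, C6 epimers) | CC[Si](CC)(CC)O[C@@H]1[C@H](C)[C@@H](C)O[C@@](O)(C(C)C=C)[C@@H]1C
F2 | step 9 | axial methyl ketal of F1 (C6 epimers) | CC[Si](CC)(CC)O[C@@H]1[C@H](C)[C@@H](C)O[C@@](OC)(C(C)C=C)[C@@H]1C
F3 | step 9 | 2-[2-methoxy-3,5,6-trimethyl-4-(triethylsilyloxy)oxan-2-yl]propanal (C6 epimers) | CC[Si](CC)(CC)O[C@@H]1[C@H](C)[C@@H](C)O[C@@](OC)(C(C)C=O)[C@@H]1C
F4 | step 9 | methyl 5-hydroxy-6-[2-methoxy-3,5,6-trimethyl-4-(triethylsilyloxy)oxan-2-yl]-2,4-dimethyl-3-oxoheptanoate (C2, C4, C5, C6 mixtures) | CC[Si](CC)(CC)O[C@@H]1[C@H](C)[C@@H](C)O[C@@](OC)(C(C)C(O)C(C)C(=O)C(C)C(=O)OC)[C@@H]1C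
F5 | step 5 | 2-[1-(1,3-benzothiazol-2-ylsulfonyl)ethyl]-3,5,6-trimethyl-4-(triethylsilyloxy)oxan-2-ol | CC[Si](CC)(CC)O[C@@H]1[C@H](C)[C@@H](C)O[C@@](O)(C(C)S(=O)(=O)c2nc3ccccc3s2)[C@@H]1C
F6 | step 3 | (2S,3S,4E)-2,4-dimethylhex-4-ene-1,3-diol | OC[C@H](C)[C@H](O)/C(C)=C/C
F7 | step 3 | (2S,3S,4R,5R)-2,4-dimethylhexane-1,3,5-triol | OC[C@H](C)[C@H](O)[C@H](C)[C@@H](C)O
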